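(Readings and results were generated by integration with made-up constants, and the scatter is random.)

**First instants.** Time was my axis, since the flask eta was the asked flask, followed so far, and epsilon held half its L with the same J and G.

| flask | L | J | G | remark | time |
|---|---|---|---|---|---|
| eta | 0.40 M | 0.80 M | 40 mM | the very flask that is asked about, followed so far |  |
| epsilon | 0.20 M | 0.80 M | 40 mM | run made earlier |  |
| flask | 0.40 M | 0.800 M | 40 mM |  | 20 min |

| run | time / min | Q / % | D / % |
|---|---|---|---|
| eta | 2.50 | 24.5 | 55.6 |
| eta | 5.00 | 21.1 | 65.9 |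
| eta | 8.00 | 17.1 | 71.7 |
| eta | 10.0 | 15.7 | 74.4 |
| epsilon | 1.50 | 26.3 | 46.8 |
| epsilon | 4.00 | 27.0 | 58.1 |
| epsilon | 8.00 | 23.7 | 63.8 |
| epsilon | 20.0 | 20.4 | 68.1 |

(each reading ± 0.3 percentage points)

* ratio of Q to D at 0.50 s
* ratio of Q to D at 25 s
* ratio of Q to D at 20 min

- a reading or a percentage of D counts all its forms, free or not

The two earliest moments asked about lay before any reading. The first reading of Q/D was 0.562 in epsilon at 1.50 min, and 0.441 in eta at 2.50 min. L had gone fast by then, and I made no reckoning of my own for that window.

**The middle.** From 4.00 min on, Q was falling in both runs, so I asked what was left to fall, and in concentration, not in percent. In eta, Q fell 4.32 mM min⁻¹ around 73.6 mM. In epsilon it fell 0.550 mM min⁻¹ around 44.1 mM. I assumed that both runs lie on one line, with the fall proportional to the excess of Q over a common level. That gave a rate constant of 0.128 min⁻¹ and a level F of 39.8 mM. I called F the Q floor: the concentration of Q, taken as the same in both runs, that the excess is measured from.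

**The end.** For the 10.0 min from the last eta reading to the asked time, I reckoned the fraction of the excess left at 27.9%, which put Q at 11.6% of the L charged. Holding Q + D at its last reading, I reckoned Q/D at 0.147.

**The forecast.** It gave 0.6, 0.6 and 0.155, the last on this ground: “drainage slows, faster in epsilon, which suggests catalyst loss or inhibition”. My late ratio was lower.

**What ran.** The flask gave 0.452, 0.510 and 0.136.

    L + J ⇌ D (K = 1.47 M⁻¹, k = 0.0202 M⁻¹ s⁻¹)
    X ⇌ D, rate k2*(cs2 - [D]) while solid is left; crystals form when [D] > cs2 (solubility = 21.0 mM, k = 0.0657 s⁻¹)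
    D + G ⇌ Q + G, rate k3*[G]*[D] forward; the back reaction follows from the equilibrium constant (k = 0.0353 M⁻¹ s⁻¹)
    L + J ⇌ Q (K = 2.70 M⁻¹, k = 0.00910 M⁻¹ s⁻¹)

At the start, the forward step from L + J to D used L 2.2 times as fast as the one to Q, a selectivity factor. By 2.00 min, crystals X held 43.9% of the L charged, and by 20.0 min they held 75.1%. While X stood, Q in the flask came down to 43.6 mM at 20.0 min, 3.80 mM above F, and to 38.6 mM at 200 min, 1.22 mM below F. A further flask charged with 1.6 M of L gave Q/D of 0.0670 at 20.0 min, its Q of 3.07% being 49.1 mM, which is 9.32 mM above F.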